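**Plan**

- Labels: dihydrobenzofuran atoms O1, C2, C3, C3a, C4–C7, C7a; ring A = 3,5-dihydroxyphenyl on C3, ring B = benzo ring, ring C = dihydrofuran, ring D = catechol on C2, ring E = catechol of the styryl arm. Cuts, in order: seven O–benzyl bonds; C3–ring A (back to a C3 carboxylic acid); C6–CH= (back to an aryl triflate); C3–C3a (back to a flavanone); C2–ring D (back to a chromone).
- Enabling feature: O1–C2(ring D)–C3–C3a of ring C is the O1–C2–C3–(C4)–C4a chain of a 2-arylchroman-4-one with the carbonyl carbon left out. A 1,2-shift of C4a from C4 to C3 closes ring C and leaves C4 as a carboxyl group on C3, the handle through which ring A enters.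
- Forward order: chromone (ring B) → flavanone (ring D added) → ring C by oxidative ring contraction → ring E by Heck reaction → ring A by decarboxylative arylation → debenzylation.
- Stereochemistry: C2 (S) comes from a catalyst-controlled conjugate addition and is not touched again. C3 is placed trans to ring D twice under control of C2: in the ring contraction, and again in the nickel arylation after decarboxylation has erased it. The E alkene comes from the Heck reaction.
- All seven phenols travel as benzyl ethers, so the last step is a Lewis-acid debenzylation at −78 °C that spares the stilbene.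

Key step: step 4

Assumption: the Pd–PyOX aryl transfer is taken to select the same enone face of a chromone as of a cyclic enone, so (R)-t-BuPyOX should give the (2S)-flavanone; if the sense proves opposite, the (S)-ligand is used.

**Route**

Step 1
Reactants: 1 5,7-dihydroxy-4H-chromen-4-one
Product: 2 5-hydroxy-4-oxo-4H-chromen-7-yl trifluoromethanesulfonate
Conditions: PhNTf2 (1.05 equiv), K2CO3 (1.2 equiv), THF–DMF, 0 °C → rt
Reagents that add atoms: N-phenylbis(trifluoromethanesulfonimide), O=S(=O)(N(c1ccccc1)S(=O)(=O)C(F)(F)F)C(F)(F)F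
Why: Selective phenol O-sulfonylation: the 7-hydroxyl is the acidic, unchelated phenol, whereas the 5-hydroxyl is locked in a hydrogen bond to the C4 carbonyl, so one equivalent of the mild triflyl donor should react at O7 only.

Step 2
Reactants: 2 5-hydroxy-4-oxo-4H-chromen-7-yl trifluoromethanesulfonate
Product: 3 5-(benzyloxy)-4-oxo-4H-chromen-7-yl trifluoromethanesulfonate
Conditions: BnBr (1.5 equiv), K2CO3 (2 equiv), n-Bu4NI (10 mol %), acetone, reflux
Reagents that add atoms: benzyl bromide, BrCc1ccccc1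
Why: Williamson etherification of the chelated 5-phenol; anhydrous K2CO3 in acetone is mild enough to leave the aryl triflate and the base-sensitive pyranone ring intact.

Step 3
Reactants: 3 5-(benzyloxy)-4-oxo-4H-chromen-7-yl trifluoromethanesulfonate; 4 [3,4-bis(benzyloxy)phenyl]boronic acid
Product: 5 (2S)-5-(benzyloxy)-2-[3,4-bis(benzyloxy)phenyl]-4-oxo-3,4-dihydro-2H-chromen-7-yl trifluoromethanesulfonate
Conditions: 4 (2 equiv), Pd(OCOCF3)2 (7.5 mol %), (R)-t-BuPyOX (9 mol %), NH4PF6 (30 mol %), H2O (5 equiv), ClCH2CH2Cl, 60 °C, air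
Reagents that add atoms: none
Why: Palladium-catalysed asymmetric conjugate addition of an arylboronic acid to a chromone: transmetalation gives a cationic aryl–divalent-palladium complex, the pyridine-oxazoline ligand decides the face of C2=C3 insertion and so sets C2 as S, and water protonates the enolate; no zerovalent palladium–phosphine species is present to insert into the C–OTf bond.

Step 4
Reactants: 5 (2S)-5-(benzyloxy)-2-[3,4-bis(benzyloxy)phenyl]-4-oxo-3,4-dihydro-2H-chromen-7-yl trifluoromethanesulfonate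
Product: 9 methyl (2S,3S)-4-(benzyloxy)-2-[3,4-bis(benzyloxy)phenyl]-6-[(trifluoromethanesulfonyl)oxy]-2,3-dihydro-1-benzofuran-3-carboxylate, via methyl enol ether 6 (not isolated), via 3-iodanyl dimethyl ketal 7 (not isolated), via trimethyl ortho ester 8 (not isolated)
Conditions: HC(OMe)3–MeOH–CH2Cl2, H2SO4 (1.5 equiv), rt; then PhI(OAc)2 (1.3 equiv), 0 °C → rt; aq. NaHCO3 work-up
Reagents that add atoms: trimethyl orthoformate, COC(OC)OC; methanol, CO; water, O
Why: H2SO4 and HC(OMe)3 turn the C4 ketone into its dimethyl ketal and the enol ether 6; PhI(OAc)2 adds its trivalent iodine to C3 of 6 on the face away from ring D while methanol caps C4 to give ketal 7, the C4–C4a bond antiperiplanar to C3–I then moves the ring B carbon C4a from C4 to C3 with loss of iodobenzene, and the dimethoxycarbenium ion left at the old C4 is caught as ortho ester 8 and hydrolysed to ester 9 on work-up. The closest known reaction type is the hypervalent-iodine (or thallium trinitrate) oxidative ring contraction of flavanones in methanol and trimethyl orthoformate to methyl trans-2-aryl-2,3-dihydrobenzofuran-3-carboxylates, a semipinacol-type 1,2-aryl shift. Ring C is closed by ring contraction and not by cyclisation of a chain: the C3–C3a bond forms through a bridged, phenonium-like three-membered transition state (formally 3-exo-tet at C3, with inversion) as the six-membered ring gives up C4. C2 is a spectator and stays S, and the new C3 centre is fixed by the C2 aryl group, because anti iodination followed by inversion in the shift leaves the carboxyl carbon trans to ring D (3S). The step needs the C4a shift to outrun both a C2-to-C3 shift of the electron-rich ring D (isoflavone-type products) and plain substitution or elimination at C3 (3-methoxyflavanone, flavone); complete ketalisation before the oxidant is added secures this, since only the C4a shift ends in a cation stabilised by two oxygen atoms, and the migrating carbon is activated by its two ortho oxygen substituents (O1 and the 5-benzyloxy group). The para triflate, a weak acceptor, costs some migratory aptitude but keeps the otherwise deactivated C4 carbonyl electrophilic enough to ketalise and is itself inert to acid and oxidant.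

Step 5
Reactants: 10 3,4-bis(benzyloxy)benzaldehyde
Product: 11 1,2-bis(benzyloxy)-4-ethenylbenzene
Conditions: Ph3PCH3Br (1.3 equiv), KOt-Bu (1.25 equiv), THF, 0 °C → rt
Reagents that add atoms: methyltriphenylphosphonium bromide, C[P+](c1ccccc1)(c1ccccc1)c1ccccc1.[Br-]
Why: Wittig methylenation of an aromatic aldehyde with the unstabilised ylide made in the flask; benzyl ethers are inert.

Step 6
Reactants: 9 methyl (2S,3S)-4-(benzyloxy)-2-[3,4-bis(benzyloxy)phenyl]-6-[(trifluoromethanesulfonyl)oxy]-2,3-dihydro-1-benzofuran-3-carboxylate; 11 1,2-bis(benzyloxy)-4-ethenylbenzene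
Product: 12 methyl (2S,3S)-4-(benzyloxy)-2-[3,4-bis(benzyloxy)phenyl]-6-{(E)-2-[3,4-bis(benzyloxy)phenyl]ethenyl}-2,3-dihydro-1-benzofuran-3-carboxylate
Conditions: 11 (1.5 equiv), PdCl2(PPh3)2 (5 mol %), LiCl (3 equiv), Et3N (3 equiv), DMF, 90 °C
Reagents that add atoms: none
Why: Mizoroki–Heck reaction of an aryl triflate: zerovalent palladium inserts into C6–OTf, LiCl turns the cationic arylpalladium triflate into the neutral chloride so that the styrene is arylated at its terminal carbon, and syn β-hydride elimination gives the E stilbene; Et3N is too weak a base to disturb the trans ester.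

Step 7
Reactants: 12 methyl (2S,3S)-4-(benzyloxy)-2-[3,4-bis(benzyloxy)phenyl]-6-{(E)-2-[3,4-bis(benzyloxy)phenyl]ethenyl}-2,3-dihydro-1-benzofuran-3-carboxylate
Product: 13 (2S,3S)-4-(benzyloxy)-2-[3,4-bis(benzyloxy)phenyl]-6-{(E)-2-[3,4-bis(benzyloxy)phenyl]ethenyl}-2,3-dihydro-1-benzofuran-3-carboxylic acid
Conditions: Me3SnOH (5 equiv), ClCH2CH2Cl, 80 °C; then 1 M HCl
Reagents that add atoms: trimethyltin hydroxide, C[Sn](C)(C)O
Why: Near-neutral methyl ester cleavage by tin-assisted hydroxide delivery, chosen because free hydroxide can open 2-aryl-2,3-dihydrobenzofuran-3-carboxylates by retro-oxa-Michael elimination through the ester enolate; both stereocentres stay as they are, the trans acid being the more stable isomer in any case.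

Step 8
Reactants: 13 (2S,3S)-4-(benzyloxy)-2-[3,4-bis(benzyloxy)phenyl]-6-{(E)-2-[3,4-bis(benzyloxy)phenyl]ethenyl}-2,3-dihydro-1-benzofuran-3-carboxylic acid
Product: 14 1,3-dioxoisoindolin-2-yl (2S,3S)-4-(benzyloxy)-2-[3,4-bis(benzyloxy)phenyl]-6-{(E)-2-[3,4-bis(benzyloxy)phenyl]ethenyl}-2,3-dihydro-1-benzofuran-3-carboxylate
Conditions: N-hydroxyphthalimide (1.1 equiv), i-PrN=C=N-i-Pr (1.1 equiv), DMAP (10 mol %), CH2Cl2, rt
Reagents that add atoms: N-hydroxyphthalimide, O=C1N(O)C(=O)c2ccccc12
Why: Steglich-type carbodiimide esterification gives the redox-active N-acyloxyphthalimide under neutral conditions.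

Step 9
Reactants: 15 1,3-bis(benzyloxy)-5-bromobenzene
Product: 17 [3,5-bis(benzyloxy)phenyl]zinc chloride, via aryllithium 16 (not isolated)
Conditions: n-BuLi (1.0 equiv), THF, −78 °C; then ZnCl2 (1.05 equiv, THF), −78 °C → rt; solution titrated and used directly
Reagents that add atoms: zinc chloride, Cl[Zn]Cl
Why: Bromine–lithium exchange, which at −78 °C outruns deprotonation of the benzylic ether positions, followed by transmetalation to zinc gives the LiCl-containing arylzinc reagent.

Step 10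
Reactants: 14 1,3-dioxoisoindolin-2-yl (2S,3S)-4-(benzyloxy)-2-[3,4-bis(benzyloxy)phenyl]-6-{(E)-2-[3,4-bis(benzyloxy)phenyl]ethenyl}-2,3-dihydro-1-benzofuran-3-carboxylate; 17 [3,5-bis(benzyloxy)phenyl]zinc chloride
Product: 18 (2S,3S)-4-(benzyloxy)-2-[3,4-bis(benzyloxy)phenyl]-3-[3,5-bis(benzyloxy)phenyl]-6-{(E)-2-[3,4-bis(benzyloxy)phenyl]ethenyl}-2,3-dihydro-1-benzofuran
Conditions: 17 (3 equiv), NiCl2·glyme (20 mol %), 4,4'-di-tert-butyl-2,2'-bipyridine (40 mol %), THF–DMF, rt
Reagents that add atoms: none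
Why: Nickel-catalysed decarboxylative Negishi-type arylation of a redox-active ester: an arylnickel species reduces 14 by single-electron transfer, CO2 and phthalimide anion leave, and the planar benzylic C3 radical is captured by nickel on the face anti to the C2 aryl group before reductive elimination, so the C3 centre is rebuilt trans to ring D (3S) under control of the untouched C2 centre.

Step 11
Reactants: 18 (2S,3S)-4-(benzyloxy)-2-[3,4-bis(benzyloxy)phenyl]-3-[3,5-bis(benzyloxy)phenyl]-6-{(E)-2-[3,4-bis(benzyloxy)phenyl]ethenyl}-2,3-dihydro-1-benzofuran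
Product: 19 4-[(2S,3S)-3-(3,5-dihydroxyphenyl)-6-[(E)-2-(3,4-dihydroxyphenyl)ethenyl]-4-hydroxy-2,3-dihydro-1-benzofuran-2-yl]benzene-1,2-diol
Conditions: BCl3 (14 equiv), C6HMe5 (21 equiv), CH2Cl2, −78 °C; then MeOH, −78 °C → rt; purification under argon
Reagents that add atoms: none
Why: Lewis-acid O-debenzylation with pentamethylbenzene as a non-basic benzyl cation scavenger; at −78 °C the stilbene should not be protonated, so acid-mediated attack of ring A on the alkene is avoided, and any reversible C2–O ionisation can only return the favoured trans ring because C3 is untouched.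

**Compound list**

1 | 5,7-dihydroxy-4H-chromen-4-one | O=c1ccoc2cc(O)cc(O)c12 | starting material
2 | 5-hydroxy-4-oxo-4H-chromen-7-yl trifluoromethanesulfonate | O=c1ccoc2cc(OS(=O)(=O)C(F)(F)F)cc(O)c12 | intermediate
3 | 5-(benzyloxy)-4-oxo-4H-chromen-7-yl trifluoromethanesulfonate | O=c1ccoc2cc(OS(=O)(=O)C(F)(F)F)cc(OCc3ccccc3)c12 | intermediate
4 | [3,4-bis(benzyloxy)phenyl]boronic acid | OB(O)c1ccc(OCc2ccccc2)c(OCc2ccccc2)c1 | starting material
5 | (2S)-5-(benzyloxy)-2-[3,4-bis(benzyloxy)phenyl]-4-oxo-3,4-dihydro-2H-chromen-7-yl trifluoromethanesulfonate | O=C1C[C@@H](c2ccc(OCc3ccccc3)c(OCc3ccccc3)c2)Oc2cc(OS(=O)(=O)C(F)(F)F)cc(OCc3ccccc3)c21 | intermediate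
6 | (2S)-5-(benzyloxy)-2-[3,4-bis(benzyloxy)phenyl]-4-methoxy-2H-chromen-7-yl trifluoromethanesulfonate (methyl enol ether) | COC1=C[C@@H](c2ccc(OCc3ccccc3)c(OCc3ccccc3)c2)Oc2cc(OS(=O)(=O)C(F)(F)F)cc(OCc3ccccc3)c21 | intermediate
7 | (2R,3R)-3-[acetoxy(phenyl)-λ3-iodanyl]-5-(benzyloxy)-2-[3,4-bis(benzyloxy)phenyl]-4,4-dimethoxy-3,4-dihydro-2H-chromen-7-yl trifluoromethanesulfonate (iodine trans to ring D; C2 arranged as in 5) | COC1(OC)[C@H](I(OC(C)=O)c2ccccc2)[C@@H](c2ccc(OCc3ccccc3)c(OCc3ccccc3)c2)Oc2cc(OS(=O)(=O)C(F)(F)F)cc(OCc3ccccc3)c21 | intermediate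
8 | (2S,3S)-4-(benzyloxy)-2-[3,4-bis(benzyloxy)phenyl]-3-(trimethoxymethyl)-2,3-dihydro-1-benzofuran-6-yl trifluoromethanesulfonate (trimethyl ortho ester) | COC(OC)(OC)[C@H]1c2c(OCc3ccccc3)cc(OS(=O)(=O)C(F)(F)F)cc2O[C@@H]1c1ccc(OCc2ccccc2)c(OCc2ccccc2)c1 | intermediate
9 | methyl (2S,3S)-4-(benzyloxy)-2-[3,4-bis(benzyloxy)phenyl]-6-[(trifluoromethanesulfonyl)oxy]-2,3-dihydro-1-benzofuran-3-carboxylate (trans) | COC(=O)[C@H]1c2c(OCc3ccccc3)cc(OS(=O)(=O)C(F)(F)F)cc2O[C@@H]1c1ccc(OCc2ccccc2)c(OCc2ccccc2)c1 | intermediate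
10 | 3,4-bis(benzyloxy)benzaldehyde | O=Cc1ccc(OCc2ccccc2)c(OCc2ccccc2)c1 | starting material
11 | 1,2-bis(benzyloxy)-4-ethenylbenzene | C=Cc1ccc(OCc2ccccc2)c(OCc2ccccc2)c1 | intermediate
12 | methyl (2S,3S)-4-(benzyloxy)-2-[3,4-bis(benzyloxy)phenyl]-6-{(E)-2-[3,4-bis(benzyloxy)phenyl]ethenyl}-2,3-dihydro-1-benzofuran-3-carboxylate | COC(=O)[C@H]1c2c(OCc3ccccc3)cc(/C=C/c3ccc(OCc4ccccc4)c(OCc4ccccc4)c3)cc2O[C@@H]1c1ccc(OCc2ccccc2)c(OCc2ccccc2)c1 | intermediate
13 | (2S,3S)-4-(benzyloxy)-2-[3,4-bis(benzyloxy)phenyl]-6-{(E)-2-[3,4-bis(benzyloxy)phenyl]ethenyl}-2,3-dihydro-1-benzofuran-3-carboxylic acid | OC(=O)[C@H]1c2c(OCc3ccccc3)cc(/C=C/c3ccc(OCc4ccccc4)c(OCc4ccccc4)c3)cc2O[C@@H]1c1ccc(OCc2ccccc2)c(OCc2ccccc2)c1 | intermediate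
14 | 1,3-dioxoisoindolin-2-yl (2S,3S)-4-(benzyloxy)-2-[3,4-bis(benzyloxy)phenyl]-6-{(E)-2-[3,4-bis(benzyloxy)phenyl]ethenyl}-2,3-dihydro-1-benzofuran-3-carboxylate | O=C(ON1C(=O)c2ccccc2C1=O)[C@H]1c2c(OCc3ccccc3)cc(/C=C/c3ccc(OCc4ccccc4)c(OCc4ccccc4)c3)cc2O[C@@H]1c1ccc(OCc2ccccc2)c(OCc2ccccc2)c1 | intermediate
15 | 1,3-bis(benzyloxy)-5-bromobenzene | Brc1cc(OCc2ccccc2)cc(OCc2ccccc2)c1 | starting material
16 | [3,5-bis(benzyloxy)phenyl]lithium | [Li]c1cc(OCc2ccccc2)cc(OCc2ccccc2)c1 | intermediate
17 | [3,5-bis(benzyloxy)phenyl]zinc chloride | Cl[Zn]c1cc(OCc2ccccc2)cc(OCc2ccccc2)c1 | intermediate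
18 | (2S,3S)-4-(benzyloxy)-2-[3,4-bis(benzyloxy)phenyl]-3-[3,5-bis(benzyloxy)phenyl]-6-{(E)-2-[3,4-bis(benzyloxy)phenyl]ethenyl}-2,3-dihydro-1-benzofuran | c1ccccc1COc1cc(OCc2ccccc2)cc([C@H]2c3c(OCc4ccccc4)cc(/C=C/c4ccc(OCc5ccccc5)c(OCc5ccccc5)c4)cc3O[C@@H]2c2ccc(OCc3ccccc3)c(OCc3ccccc3)c2)c1 | intermediate
19 | 4-[(2S,3S)-3-(3,5-dihydroxyphenyl)-6-[(E)-2-(3,4-dihydroxyphenyl)ethenyl]-4-hydroxy-2,3-dihydro-1-benzofuran-2-yl]benzene-1,2-diol | Oc1cc(O)cc([C@H]2c3c(O)cc(/C=C/c4ccc(O)c(O)c4)cc3O[C@@H]2c2ccc(O)c(O)c2)c1 | target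

**Count and risks**

Total steps: 11. Longest linear sequence: 9 steps (1, 2, 3, 4, 6, 7, 8, 10, 11) from compound 1.

Steps most likely to fail:

1. Step 4. The electron-rich ring D may shift from C2 to C3 faster than the ring B carbon, or the iodane may be displaced by methanol or eliminated toward the flavone. Slow ketalisation of the hindered C4 carbonyl would favour both, and acid-induced ionisation of the benzylic C2–O bond would erode enantiomeric purity. The fallback sets out from 5 and comes back at 9, making the same C3–C3a bond by a Wolff ring contraction. Flavanone 5 would be deprotonated at C3 (LiN(SiMe3)2, THF, −78 °C) and acylated with 2,2,2-trifluoroethyl trifluoroacetate to the 3-(trifluoroacetyl)flavanone F1. Deacylative diazo transfer (MsN3, Et3N, MeCN) would give the 3-diazoflavanone F2. Irradiation at 365 nm in methanol would expel N2 while the ring B carbon shifts from the carbonyl carbon to C3, giving the ring-contracted ketene F3, which methanol traps. The ester should form largely as the cis isomer F4 (protonation anti to ring D), which DBU in CH2Cl2 equilibrates to the trans ester 9.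

2. Step 10. The hindered benzylic C3 radical may be captured too slowly by nickel, so that dimerisation, reduction, or loss of the C2 hydrogen with aromatisation to the benzofuran take over. The arylzinc reagent may also acylate on the activated ester, and aryl delivery may not be fully trans. The fallback sets out from 14 (and aryllithium 16) and comes back at 18. Quenching 16 with I2 would give 1,3-bis(benzyloxy)-5-iodobenzene F5. Compound 14 would be joined to it by reductive cross-electrophile coupling (NiBr2·glyme, 4,4'-di-tert-butyl-2,2'-bipyridine, zinc dust, N,N-dimethylacetamide, rt). Here the aryl group reaches nickel by oxidative addition, and no organozinc nucleophile meets the activated ester.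

3. Step 7. Ring C may open by retro-oxa-Michael elimination through the ester enolate, or the hindered ester may cleave incompletely. The fallback sets out from 12 and comes back at 13 by a reduction–oxidation sequence. i-Bu2AlH (CH2Cl2, −78 °C) would reduce the ester to the primary alcohol F6. Dess–Martin periodinane (NaHCO3, CH2Cl2) would give the aldehyde F7. Pinnick oxidation (NaClO2, NaH2PO4, 2-methyl-2-butene, t-BuOH–H2O) would then give acid 13, so the ester is never exposed to hydroxide.

**Further compounds**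

F1 | step 4 | (2S)-5-(benzyloxy)-2-[3,4-bis(benzyloxy)phenyl]-4-oxo-3-(trifluoroacetyl)-3,4-dihydro-2H-chromen-7-yl trifluoromethanesulfonate (C3 epimers or enol) | O=C1C(C(=O)C(F)(F)F)[C@@H](c2ccc(OCc3ccccc3)c(OCc3ccccc3)c2)Oc2cc(OS(=O)(=O)C(F)(F)F)cc(OCc3ccccc3)c21
F2 | step 4 | (2R)-5-(benzyloxy)-2-[3,4-bis(benzyloxy)phenyl]-3-diazo-4-oxo-3,4-dihydro-2H-chromen-7-yl trifluoromethanesulfonate (C2 arranged as in 5) | O=C1C(=[N+]=[N-])[C@@H](c2ccc(OCc3ccccc3)c(OCc3ccccc3)c2)Oc2cc(OS(=O)(=O)C(F)(F)F)cc(OCc3ccccc3)c21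
F3 | step 4 | (2R)-4-(benzyloxy)-2-[3,4-bis(benzyloxy)phenyl]-3-(oxomethylidene)-2,3-dihydro-1-benzofuran-6-yl trifluoromethanesulfonate (ketene; C2 arranged as in 5) | O=C=C1c2c(OCc3ccccc3)cc(OS(=O)(=O)C(F)(F)F)cc2O[C@@H]1c1ccc(OCc2ccccc2)c(OCc2ccccc2)c1
F4 | step 4 | methyl (2S,3R)-4-(benzyloxy)-2-[3,4-bis(benzyloxy)phenyl]-6-[(trifluoromethanesulfonyl)oxy]-2,3-dihydro-1-benzofuran-3-carboxylate (cis) | COC(=O)[C@@H]1c2c(OCc3ccccc3)cc(OS(=O)(=O)C(F)(F)F)cc2O[C@@H]1c1ccc(OCc2ccccc2)c(OCc2ccccc2)c1
F5 | step 10 | 1,3-bis(benzyloxy)-5-iodobenzene | Ic1cc(OCc2ccccc2)cc(OCc2ccccc2)c1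
F6 | step 7 | [(2S,3R)-4-(benzyloxy)-2-[3,4-bis(benzyloxy)phenyl]-6-{(E)-2-[3,4-bis(benzyloxy)phenyl]ethenyl}-2,3-dihydro-1-benzofuran-3-yl]methanol (trans) | OC[C@H]1c2c(OCc3ccccc3)cc(/C=C/c3ccc(OCc4ccccc4)c(OCc4ccccc4)c3)cc2O[C@@H]1c1ccc(OCc2ccccc2)c(OCc2ccccc2)c1
F7 | step 7 | (2S,3S)-4-(benzyloxy)-2-[3,4-bis(benzyloxy)phenyl]-6-{(E)-2-[3,4-bis(benzyloxy)phenyl]ethenyl}-2,3-dihydro-1-benzofuran-3-carbaldehyde (trans) | O=C[C@H]1c2c(OCc3ccccc3)cc(/C=C/c3ccc(OCc4ccccc4)c(OCc4ccccc4)c3)cc2O[C@@H]1c1ccc(OCc2ccccc2)c(OCc2ccccc2)c1
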